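**Plan** (unprimed locants = the 5,7-dihydroxy chromanone A; doubly primed locants = the 5-hydroxy-7-methoxy chromanone B; the same locants are kept for these atoms in all intermediates)

1. Retrosynthesis: each chromanone is cut at its aryl ether bond (O1–C8a, O1''–C8a'') and its ketone–aryl bond (C4–C4a, C4''–C4a''). Both benzo rings become 3,5-dioxygenated benzynes, and the core C2–C3–C3''–C2'' becomes an all-trans γ-lactone (O1''–C2''–C3''–C3–C4=O) with a free C2 carbinol and a C4'' methyl ester. The lactone is cut by two aldol disconnections (C2–C3, C2''–C3'') to a succinate.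
2. Enabling feature: in chromanone A the adjacent benzo carbons C8a and C4a carry O1 and the C4 carbonyl, with the C5 oxygen beside C4a. This is the pattern left when an O-nucleophile and an acyl carbon add across a 3-alkoxyaryne. O1'' is γ to C4, so C4 can be stored as a lactone that the ring-closing acylation opens.
3. Forward: Evans syn-aldol/lactonisation (C2''–C3''), auxiliary removal, dianion anti-aldol (C2–C3), esterification; aryne annulation 1 closes the pyranone of chromanone A and frees O1''; aryne annulation 2 closes chromanone B; one deprotection.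
4. Stereochemistry: C2''/C3'' come from the (S)-4-benzyloxazolidinone. C3 is set by attack anti to the C3'' carboxyl on the lactone, and C2 by the chair transition state of the E-lactone enolate. Neither annulation breaks a bond to a stereocentre, so anti becomes 2,3-trans and syn becomes 2'',3''-cis.

Key step: step 8

**Step 1**
Reactants: 1 (S)-4-benzyl-1,3-oxazolidin-2-one; 2 methyl 4-chloro-4-oxobutanoate
Product: 3 methyl 4-[(4S)-4-benzyl-2-oxo-1,3-oxazolidin-3-yl]-4-oxobutanoate
Conditions: n-BuLi, THF, −78 °C; then 2, −78 → 0 °C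
Reagents that add atoms: none
Why: N-acylation of the lithiated oxazolidinone by the acid chloride, which is far more electrophilic than the methyl ester end, should give the imide without touching the stereocentre.

**Step 2**
Reactants: 3; 4 4-methoxybenzaldehyde
Product: 6 (4S)-4-benzyl-3-[(2S,3S)-2-(4-methoxyphenyl)-5-oxooxolane-3-carbonyl]-1,3-oxazolidin-2-one, via syn-aldol adduct 5 (not isolated)
Conditions: Bu2BOTf, i-Pr2NEt, CH2Cl2, 0 °C; 4, −78 → 0 °C; pH 7 buffer, MeOH, H2O2; then PPTS (cat.), CH2Cl2, 23 °C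
Reagents that add atoms: none
Why: Evans syn-aldol reaction of the Z-boron enolate through a chair transition state, with the aldehyde on the enolate face away from the auxiliary benzyl group, should set C3'' (S) and C2'' (S), and the γ-hydroxy ester then lactonises to the 2,3-trans lactone with loss of methanol.

**Step 3**
Reactants: 6
Product: 7 (2S,3S)-2-(4-methoxyphenyl)-5-oxooxolane-3-carboxylic acid
Conditions: LiOH, H2O2, THF/H2O, 0 °C; Na2SO3; HCl to pH 2
Reagents that add atoms: hydrogen peroxide, OO (acts as LiOOH and supplies the carboxyl OH oxygen)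
Why: Hydroperoxide cleavage of the N-acyloxazolidinone attacks the exocyclic carbonyl selectively, any lactone opened by hydroxide recloses on acidification, and the weakly basic medium should not epimerise C3''.

**Step 4**
Reactants: 7; 4 4-methoxybenzaldehyde
Product: 8 (2S,3S,4R)-4-[(S)-hydroxy(4-methoxyphenyl)methyl]-2-(4-methoxyphenyl)-5-oxooxolane-3-carboxylic acid
Conditions: LiN(SiMe3)2 (2.2 equiv), THF, −78 °C; 4, −78 °C; AcOH, −78 °C
Reagents that add atoms: none
Why: Aldol addition of the carboxylate–lactone enolate dianion (the carboxylate shields C3''–H, so only the lactone CH2 is enolised) should occur on the ring face anti to the C3'' carboxylate, setting C3 (R), and through the chair Zimmerman–Traxler transition state of the E-configured cyclic enolate, setting the anti carbinol C2 (S).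

**Step 5**
Reactants: 8
Product: 9 methyl (2S,3S,4R)-4-[(S)-hydroxy(4-methoxyphenyl)methyl]-2-(4-methoxyphenyl)-5-oxooxolane-3-carboxylate
Conditions: TMSCHN2, PhMe/MeOH, 0 °C
Reagents that add atoms: (trimethylsilyl)diazomethane, C[Si](C)(C)C=[N+]=[N-] (supplies the ester CH3 carbon)
Why: Methyl ester formation with (trimethylsilyl)diazomethane is neutral, so the β-hydroxy lactone is exposed neither to base (retro-aldol) nor to acid.

**Step 6**
Reactants: 10 3,5-bis(benzyloxy)phenol
Product: 11 3,5-bis(benzyloxy)-2-bromophenol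
Conditions: NBS, i-Pr2NH (cat.), CH2Cl2, −78 → 0 °C
Reagents that add atoms: N-bromosuccinimide, O=C1CCC(=O)N1Br
Why: Amine-catalysed ortho-bromination of the phenol with NBS should deliver bromine next to the hydroxyl group, at one of the two equivalent positions between OH and OBn, not at the position between the two benzyloxy groups.

**Step 7**
Reactants: 11
Product: 14 3,5-bis(benzyloxy)-2-(trimethylsilyl)phenyl trifluoromethanesulfonate, via silyl ether 12 (not isolated), via lithium silylphenoxide 13 (not isolated)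
Conditions: HN(SiMe3)2, THF, 65 °C; concentrate; n-BuLi, THF, −100 °C; Tf2O, −100 → 0 °C
Reagents that add atoms: hexamethyldisilazane, C[Si](C)(C)N[Si](C)(C)C; trifluoromethanesulfonic anhydride, O=S(=O)(OS(=O)(=O)C(F)(F)F)C(F)(F)F
Why: O-silylation, bromine–lithium exchange and 1,3-retro-Brook migration of silicon from oxygen to carbon give the 2-silylphenoxide, whose triflation completes the standard preparation of an ortho-silylaryl triflate.

**Step 8**
Reactants: 9; 14
Product: 16 methyl (2S,3S)-2-[(2S,3R)-5,7-bis(benzyloxy)-2-(4-methoxyphenyl)-4-oxo-3,4-dihydro-2H-chromen-3-yl]-3-hydroxy-3-(4-methoxyphenyl)propanoate, via 3,5-bis(benzyloxy)benzyne 15 (not isolated)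
Conditions: KF, 18-crown-6, THF, −20 → 0 °C; 14 (1.05 equiv) added slowly
Reagents that add atoms: none
Why: Proposed new method: fluoride desilylates 14 to aryne 15; the fluoride-activated C2 hydroxyl of 9 adds to the aryne carbon remote from the neighbouring benzyloxy group (the more linear, more electrophilic end of the distorted triple bond, which places the developing carbanion on the carbon flanked by the inductively withdrawing OBn), the aryl anion adds to the lactone carbonyl C4, and collapse of the bicyclic lactol alkoxide breaks C4–O1'', opening the lactone and releasing the C2'' alkoxide, which takes the proton of the next molecule of 9. The closest known reaction type is the fluoride-mediated annulation of arynes with salicylate esters to xanthones (O-addition, then capture of the aryl anion by the ester), with the insertion of arynes into the N–acyl bond of β-lactams as a second relative; new are the aliphatic secondary alcohol and the lactone as acyl partner. The pyranone of chromanone A closes by 6-exo-trig attack of the aryl carbanion C4a on C4, after intermolecular formation of O1–C8a. No stereocentre is created: C2 keeps its configuration because its C–O bond is never broken and C3, C3'' and C2'' are not touched, so the anti-aldol pattern becomes 2,3-trans. The step needs the right orientation of the aryne (secured by its C3 benzyloxy group, which ends up as C5–OBn), acyl capture faster than protonation of the aryl anion (aprotic medium, low temperature, a reactive γ-lactone carbonyl reached through a six-membered transition state while the methyl ester would need seven), O-arylation faster than retro-aldol cleavage (weakly basic fluoride at −20 °C) and a single arylation (1.05 equiv of 14, the product alkoxide being quenched by proton transfer).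

**Step 9**
Reactants: 17 3,5-dimethoxyphenol
Product: 18 2-bromo-3,5-dimethoxyphenol
Conditions: NBS, i-Pr2NH (cat.), CH2Cl2, −78 → 0 °C
Reagents that add atoms: N-bromosuccinimide, O=C1CCC(=O)N1Br
Why: The same amine-catalysed ortho-bromination should place bromine between OH and OMe, the two ortho positions again being equivalent.

**Step 10**
Reactants: 18
Product: 21 3,5-dimethoxy-2-(trimethylsilyl)phenyl trifluoromethanesulfonate, via silyl ether 19 (not isolated), via lithium silylphenoxide 20 (not isolated)
Conditions: HN(SiMe3)2, THF, 65 °C; concentrate; n-BuLi, THF, −100 °C; Tf2O, −100 → 0 °C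
Reagents that add atoms: hexamethyldisilazane, C[Si](C)(C)N[Si](C)(C)C; trifluoromethanesulfonic anhydride, O=S(=O)(OS(=O)(=O)C(F)(F)F)C(F)(F)F
Why: The same silylation, bromine–lithium exchange, retro-Brook shift and triflation sequence as in step 7 should give the second ortho-silylaryl triflate.

**Step 11**
Reactants: 16; 21
Product: 23 (2S,3R)-5,7-bis(benzyloxy)-3-[(2S,3S)-5,7-dimethoxy-2-(4-methoxyphenyl)-4-oxo-3,4-dihydro-2H-chromen-3-yl]-2-(4-methoxyphenyl)-2,3-dihydro-4H-chromen-4-one, via 3,5-dimethoxybenzyne 22 (not isolated)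
Conditions: KF, 18-crown-6, THF, −20 → 0 °C; 21 (1.3 equiv) added slowly
Reagents that add atoms: none
Why: Proposed new method: the same sequence as in step 8 with the methyl ester as acyl partner, in which the C2'' alkoxide adds to aryne 22 at the carbon remote from the neighbouring methoxy group, the aryl anion attacks the ester carbonyl C4'' through a six-membered transition state (the ketone of chromanone A would need seven) and methoxide leaves and is buffered by unreacted 16; the closest known type is again the aryne–salicylate annulation to xanthones, and since C2'' is retained and C3'' untouched the syn-aldol pattern becomes the 2'',3''-cis chromanone B.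

**Step 12**
Reactants: 23
Product: 24 (2S,3R)-5,7-dihydroxy-3-[(2S,3S)-5-hydroxy-7-methoxy-2-(4-methoxyphenyl)-4-oxo-3,4-dihydro-2H-chromen-3-yl]-2-(4-methoxyphenyl)-2,3-dihydro-4H-chromen-4-one (the target)
Conditions: BCl3, C6HMe5, CH2Cl2, −78 → 0 °C; H2O
Reagents that add atoms: none
Why: Lewis acid ether cleavage with BCl3 should remove the two aryl benzyl ethers at −78 °C (pentamethylbenzene traps the benzyl cation) and, on warming, the 5''-methyl ether through its boron chelate with the C4'' carbonyl (chelation-controlled peri-demethylation), while the non-chelated 7''- and 4'-methyl ethers survive and the base-free medium should leave C3 and C3'' unepimerised.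

**Compound list**

1 | (S)-4-benzyl-1,3-oxazolidin-2-one | O=C1N[C@@H](Cc2ccccc2)CO1 | starting material
2 | methyl 4-chloro-4-oxobutanoate | COC(=O)CCC(Cl)=O | starting material
3 | methyl 4-[(4S)-4-benzyl-2-oxo-1,3-oxazolidin-3-yl]-4-oxobutanoate | COC(=O)CCC(=O)N1C(=O)OC[C@@H]1Cc1ccccc1 | intermediate
4 | 4-methoxybenzaldehyde | COc1ccc(C=O)cc1 | starting material
5 | methyl (3S,4S)-3-[(4S)-4-benzyl-2-oxo-1,3-oxazolidine-3-carbonyl]-4-hydroxy-4-(4-methoxyphenyl)butanoate | COC(=O)C[C@H](C(=O)N1C(=O)OC[C@@H]1Cc1ccccc1)[C@H](O)c1ccc(OC)cc1 | intermediate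
6 | (4S)-4-benzyl-3-[(2S,3S)-2-(4-methoxyphenyl)-5-oxooxolane-3-carbonyl]-1,3-oxazolidin-2-one | O=C1C[C@H](C(=O)N2C(=O)OC[C@@H]2Cc2ccccc2)[C@@H](c2ccc(OC)cc2)O1 | intermediate
7 | (2S,3S)-2-(4-methoxyphenyl)-5-oxooxolane-3-carboxylic acid | O=C1C[C@H](C(=O)O)[C@@H](c2ccc(OC)cc2)O1 | intermediate
8 | (2S,3S,4R)-4-[(S)-hydroxy(4-methoxyphenyl)methyl]-2-(4-methoxyphenyl)-5-oxooxolane-3-carboxylic acid | O=C1[C@@H]([C@H](O)c2ccc(OC)cc2)[C@H](C(=O)O)[C@@H](c2ccc(OC)cc2)O1 | intermediate
9 | methyl (2S,3S,4R)-4-[(S)-hydroxy(4-methoxyphenyl)methyl]-2-(4-methoxyphenyl)-5-oxooxolane-3-carboxylate | O=C1[C@@H]([C@H](O)c2ccc(OC)cc2)[C@H](C(=O)OC)[C@@H](c2ccc(OC)cc2)O1 | intermediate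
10 | 3,5-bis(benzyloxy)phenol | Oc1cc(OCc2ccccc2)cc(OCc2ccccc2)c1 | starting material
11 | 3,5-bis(benzyloxy)-2-bromophenol | Oc1cc(OCc2ccccc2)cc(OCc2ccccc2)c1Br | intermediate
12 | [3,5-bis(benzyloxy)-2-bromophenoxy]trimethylsilane | C[Si](C)(C)Oc1cc(OCc2ccccc2)cc(OCc2ccccc2)c1Br | intermediate
13 | lithium 3,5-bis(benzyloxy)-2-(trimethylsilyl)phenolate | [Li+].[O-]c1cc(OCc2ccccc2)cc(OCc2ccccc2)c1[Si](C)(C)C | intermediate
14 | 3,5-bis(benzyloxy)-2-(trimethylsilyl)phenyl trifluoromethanesulfonate | C[Si](C)(C)c1c(OCc2ccccc2)cc(OCc2ccccc2)cc1OS(=O)(=O)C(F)(F)F | intermediate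
15 | 3,5-bis(benzyloxy)-1,2-didehydrobenzene (aryne) | C1#CC(OCc2ccccc2)=CC(OCc2ccccc2)=C1 | intermediate
16 | methyl (2S,3S)-2-[(2S,3R)-5,7-bis(benzyloxy)-2-(4-methoxyphenyl)-4-oxo-3,4-dihydro-2H-chromen-3-yl]-3-hydroxy-3-(4-methoxyphenyl)propanoate | COc1ccc([C@H]2Oc3cc(OCc4ccccc4)cc(OCc4ccccc4)c3C(=O)[C@@H]2[C@H](C(=O)OC)[C@H](O)c2ccc(OC)cc2)cc1 | intermediate
17 | 3,5-dimethoxyphenol | COc1cc(O)cc(OC)c1 | starting material
18 | 2-bromo-3,5-dimethoxyphenol | COc1cc(O)c(Br)c(OC)c1 | intermediate
19 | (2-bromo-3,5-dimethoxyphenoxy)trimethylsilane | COc1cc(O[Si](C)(C)C)c(Br)c(OC)c1 | intermediate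
20 | lithium 3,5-dimethoxy-2-(trimethylsilyl)phenolate | [Li+].[O-]c1cc(OC)cc(OC)c1[Si](C)(C)C | intermediate
21 | 3,5-dimethoxy-2-(trimethylsilyl)phenyl trifluoromethanesulfonate | COc1cc(OC)c([Si](C)(C)C)c(OS(=O)(=O)C(F)(F)F)c1 | intermediate
22 | 3,5-dimethoxy-1,2-didehydrobenzene (aryne) | C1#CC(OC)=CC(OC)=C1 | intermediate
23 | (2S,3R)-5,7-bis(benzyloxy)-3-[(2S,3S)-5,7-dimethoxy-2-(4-methoxyphenyl)-4-oxo-3,4-dihydro-2H-chromen-3-yl]-2-(4-methoxyphenyl)-2,3-dihydro-4H-chromen-4-one | COc1ccc([C@H]2Oc3cc(OCc4ccccc4)cc(OCc4ccccc4)c3C(=O)[C@@H]2[C@@H]2C(=O)c3c(OC)cc(OC)cc3O[C@@H]2c2ccc(OC)cc2)cc1 | intermediate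
24 | (2S,3R)-5,7-dihydroxy-3-[(2S,3S)-5-hydroxy-7-methoxy-2-(4-methoxyphenyl)-4-oxo-3,4-dihydro-2H-chromen-3-yl]-2-(4-methoxyphenyl)-2,3-dihydro-4H-chromen-4-one | COc1ccc([C@H]2Oc3cc(O)cc(O)c3C(=O)[C@@H]2[C@@H]2C(=O)c3c(O)cc(OC)cc3O[C@@H]2c2ccc(OC)cc2)cc1 | target

**Step count**

Total steps: 12. Longest linear sequence: 8 (steps 1, 2, 3, 4, 5, 8, 11, 12).

**Steps most likely to fail**

Step 8. The aryl anion may be protonated before it reaches the lactone carbonyl, the alkoxide may fragment by retro-aldol cleavage, or the released C2'' alkoxide may be arylated a second time. The fallback uses known reactions, sets out from 9 and comes back at 16, making the ether bond and the ketone–aryl bond one after the other. Dess–Martin oxidation of 9 gives methyl (2S,3S,4R)-4-(4-methoxybenzoyl)-2-(4-methoxyphenyl)-5-oxooxolane-3-carboxylate F1. Chelation-controlled reduction with Zn(BH4)2 (Et2O, −78 °C) should give the syn, C2-epimeric alcohol methyl (2S,3S,4R)-4-[(R)-hydroxy(4-methoxyphenyl)methyl]-2-(4-methoxyphenyl)-5-oxooxolane-3-carboxylate F2. Mitsunobu etherification of this alcohol with bromophenol 11 (PPh3, DIAD, THF, 0 °C) inverts C2 back to (S) and gives methyl (2S,3S,4R)-4-[(S)-[3,5-bis(benzyloxy)-2-bromophenoxy](4-methoxyphenyl)methyl]-2-(4-methoxyphenyl)-5-oxooxolane-3-carboxylate F3. Bromine–lithium exchange (t-BuLi, THF, −100 °C) and Parham cyclisation of the aryllithium onto the lactone carbonyl then form the same C4–C4a bond, open the lactone and return 16.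

Step 11. The expelled methoxide may epimerise C3'' and erase the cis relationship, the alkoxide may undergo retro-aldol cleavage, or the aryl anion may be protonated instead of acylated. The fallback uses known reactions, sets out from 16 and comes back at 23. Palladium-catalysed etherification of 16 with 1-bromo-3,5-dimethoxybenzene (Pd2(dba)3, RockPhos, Cs2CO3, toluene, 80 °C) keeps C2'' because its C–O bond is not broken and gives methyl (2S,3S)-2-[(2S,3R)-5,7-bis(benzyloxy)-2-(4-methoxyphenyl)-4-oxo-3,4-dihydro-2H-chromen-3-yl]-3-(3,5-dimethoxyphenoxy)-3-(4-methoxyphenyl)propanoate F4. Neutral ester cleavage with Me3SnOH (1,2-dichloroethane, 70 °C) gives (2S,3S)-2-[(2S,3R)-5,7-bis(benzyloxy)-2-(4-methoxyphenyl)-4-oxo-3,4-dihydro-2H-chromen-3-yl]-3-(3,5-dimethoxyphenoxy)-3-(4-methoxyphenyl)propanoic acid F5. Intramolecular Friedel–Crafts acylation through the mixed anhydride ((CF3CO)2O, CH2Cl2, 0 °C), at either of the two equivalent positions ortho to the ether oxygen, closes chromanone B and returns 23.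

Step 4. The aldehyde face may be poorly discriminated, giving a mixture of carbinol epimers at C2, and the aldolate may equilibrate by retro-aldol reaction. The fallback sets out from 7 and comes back at 8, moving control of C2 from the enolate to a catalyst. Crossed Claisen acylation of the dianion of 7 with methyl 4-methoxybenzoate (LiN(SiMe3)2, 3.3 equiv, THF, −78 → 0 °C) gives (2S,3S,4R)-4-(4-methoxybenzoyl)-2-(4-methoxyphenyl)-5-oxooxolane-3-carboxylic acid F6. Noyori asymmetric transfer hydrogenation of the aryl ketone with RuCl[(S,S)-TsDPEN](p-cymene) in HCO2H/Et3N should set C2 (S) under catalyst control while the acidic C3 settles trans to the C3'' carboxyl (dynamic kinetic resolution), returning 8.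

**Further compounds**

F1 | step 8 | methyl (2S,3S,4R)-4-(4-methoxybenzoyl)-2-(4-methoxyphenyl)-5-oxooxolane-3-carboxylate | O=C1[C@@H](C(=O)c2ccc(OC)cc2)[C@H](C(=O)OC)[C@@H](c2ccc(OC)cc2)O1
F2 | step 8 | methyl (2S,3S,4R)-4-[(R)-hydroxy(4-methoxyphenyl)methyl]-2-(4-methoxyphenyl)-5-oxooxolane-3-carboxylate | O=C1[C@@H]([C@@H](O)c2ccc(OC)cc2)[C@H](C(=O)OC)[C@@H](c2ccc(OC)cc2)O1
F3 | step 8 | methyl (2S,3S,4R)-4-[(S)-[3,5-bis(benzyloxy)-2-bromophenoxy](4-methoxyphenyl)methyl]-2-(4-methoxyphenyl)-5-oxooxolane-3-carboxylate | O=C1[C@@H]([C@H](Oc2cc(OCc3ccccc3)cc(OCc3ccccc3)c2Br)c2ccc(OC)cc2)[C@H](C(=O)OC)[C@@H](c2ccc(OC)cc2)O1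
F4 | step 11 | methyl (2S,3S)-2-[(2S,3R)-5,7-bis(benzyloxy)-2-(4-methoxyphenyl)-4-oxo-3,4-dihydro-2H-chromen-3-yl]-3-(3,5-dimethoxyphenoxy)-3-(4-methoxyphenyl)propanoate | COc1ccc([C@H]2Oc3cc(OCc4ccccc4)cc(OCc4ccccc4)c3C(=O)[C@@H]2[C@H](C(=O)OC)[C@H](Oc2cc(OC)cc(OC)c2)c2ccc(OC)cc2)cc1
F5 | step 11 | (2S,3S)-2-[(2S,3R)-5,7-bis(benzyloxy)-2-(4-methoxyphenyl)-4-oxo-3,4-dihydro-2H-chromen-3-yl]-3-(3,5-dimethoxyphenoxy)-3-(4-methoxyphenyl)propanoic acid | COc1ccc([C@H]2Oc3cc(OCc4ccccc4)cc(OCc4ccccc4)c3C(=O)[C@@H]2[C@H](C(=O)O)[C@H](Oc2cc(OC)cc(OC)c2)c2ccc(OC)cc2)cc1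
F6 | step 4 | (2S,3S,4R)-4-(4-methoxybenzoyl)-2-(4-methoxyphenyl)-5-oxooxolane-3-carboxylic acid | O=C1[C@@H](C(=O)c2ccc(OC)cc2)[C@H](C(=O)O)[C@@H](c2ccc(OC)cc2)O1
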